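In a one-step world where Q goes whenever two Q meet, the reciprocal of cQ rises steadily with time, and the share of Q left is one over one plus s times charge times time. The runs can show whether our flask behaves like that.

| flask | Q | E | remark | time |
|---|---|---|---|---|
| Monday's | 5 mM | 9.5 mM | run made earlier |  |
| Friday's | 7.5 mM | 9.5 mM | run made earlier |  |
| Tuesday's | 10 mM | 14 mM | run made earlier |  |
| flask | 10 mM | 9.50 mM |  | 6.0 min |

| run | time / min | Q / % | X / % |
|---|---|---|---|
| Monday's | 0.417 | 60 | 13 |
| Monday's | 0.667 | 44 | 18 |
| Monday's | 1.00 | 34 | 22 |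
| Monday's | 2.00 | 19 | 29 |
| Monday's | 3.00 | 16 | 34 |
| Monday's | 5.00 | 6 | 35 |
| Friday's | 0.333 | 54 | 10 |
| Friday's | 1.00 | 30 | 16 |
| Friday's | 1.50 | 20 | 22 |
| Friday's | 2.50 | 13 | 24 |
| Friday's | 4.00 | 8 | 27 |
| Friday's | 5.00 | 8 | 23 |
| Tuesday's | 0.417 | 42 | 16 |
| Tuesday's | 0.667 | 27 | 16 |
| Tuesday's | 1.33 | 17 | 21 |
| Tuesday's | 2.50 | 7 | 29 |
| Tuesday's | 5.00 | 5 | 32 |

(standard deviation of a reading: 2 percentage points)

* part of the Q that has reacted at 6.0 min
* share of free E in free E and D together, at 6.0 min

- the numbers in the tables scatter with a standard deviation of 2 percentage points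
- the earlier runs do not show how much of E is bound; that part of a forecast is a guess

From each run we take a middle reading, where Q has mostly gone but stands clear of the scatter. Monday's at 1.00 min gives 0.388 mM⁻¹ min⁻¹, Friday's at 1.50 min gives 0.356 mM⁻¹ min⁻¹, and Tuesday's at 1.33 min gives 0.367 mM⁻¹ min⁻¹. Tuesday's run, with 14 mM of E, lies below Monday's and above Friday's, so in these three readings the extra E does not show. The mean, 0.370 mM⁻¹ min⁻¹, is our loss constant s, the rise of the reciprocal of cQ per minute; the usual term is an apparent second-order rate constant.

We reckon just the small part, the Q left. By the rule, this flask leaves 4.31% at 6.0 min. The second way uses a late reading. Here s times charge times time is 22.2, so the one is a small correction and the share left goes nearly as one over the time. Tuesday's run, with the same charge of Q, left 5% at 5.00 min, which scales to 4.17%. That run held more E than this flask, and its reading carries a scatter of 2 percentage points, but the two ways agree, so we commit to 95.7% reacted. For fr we have no reckoning.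

The forecast gives 95.5% reacted, close to ours, and 50% for fr, saying “I guess about half, with wide limits”.

The flask gives 96.3% reacted and 52.2% for fr.

    Q + E → L + X (k = 0.910 M⁻¹ s⁻¹)
    E + L ⇌ D, settled at all times (K = 2.10 × 10⁵ M⁻¹)
    L + X → Z (k = 0.730 M⁻¹ s⁻¹)
    2 Q → J (k = 2.10 M⁻¹ s⁻¹)
    E ⇌ G (K = 1.00, k = 0.0110 s⁻¹)

Just after the start, Q goes 4.9 times as fast by the path from 2 Q to J as by the path with E. Our rule left 4.31% where the flask leaves 3.70%; at 3.00 min it gives 8.26%, and the flask holds 8.48%.

In a neighbour flask with 25 mM of Q, the same s leaves 1.77% at 6.0 min. Computed, that neighbour flask has 98.2% reacted, with 1.8% of its Q left.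

The data stem from a simulated flask with made-up constants; scatter was added.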